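## Analysis of the target

The target is a diaryl ether of two benzene rings, with no stereocentre and no ring fusion. Ring A is a 1,2,4-trioxygenated benzene: pentyl at a1, hydrogen at a2 and a4, free hydroxyls at a3 and a5, and the ether oxygen at a6. Ring B carries the ether oxygen at b1, a methoxy group at b3, a pentanoyl group at b5 and a carboxyl at b6, so the acid sits between the ether and the ketone. The sensitive points are the electron-rich resorcinol ring A (oxidation, electrophilic substitution), the 2-acylbenzoic acid (ring–chain tautomerism to a hydroxy-lactone; a photoactive and reducible aryl ketone) and the single O-methyl group, which forbids an unselective ether cleavage at the end. The difficulty is the ether: a6 has two ortho substituents and b1 one, both carbons belong to electron-rich rings, and ring A needs a third oxygen that a simple pentylresorcinol does not have. The strategy rests on the pattern of ring A: the a5 hydroxyl is next to the ether carbon a6 and meta to the a3 oxygen, with hydrogen at a2 and a4. This is what a vinylketene bearing the aryloxy group at its alkene terminus and an alkoxyacetylene would give, so the ether bond can be made on a vinyl carbon before ring A exists.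

## Retrosynthetic reasoning

**30 to 29.** The two ring A hydroxyls and the b6 carboxyl are traced back to three benzyl groups. One neutral hydrogenolysis should then release all three, and the b3 methyl ether is never at risk.

**29 to 28 to 26.** The b5 ketone is taken back to the carbinol 28, and the carbinol and the b6 carboxyl are joined as the five-membered lactone of 26. The lactone hides both the acid and the aryl ketone during the diazo and photochemical steps. Forward, the lactone is opened with alkali, the carboxylate 27 is trapped as its benzyl ester before it can close again, and the carbinol is oxidised.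

**26 to 25.** The O–benzyl bond on the a5 oxygen is cut. A free, electron-rich phenol would not survive the oxidation of step 15, and this group leaves together with the others.

**25 to 15 and 20.** This is the key disconnection. Ring A is cut at a1–a2, a2–a3, a4–a5 and a5–a6, which leaves the alpha-diazo enone 15 and the ynol ether 20. Ring A then arrives aromatic, with its three oxygens in place and with a5 and a3 already differentiated (free hydroxyl against benzyl ether). No aryl–oxygen bond has to be made at a hindered carbon.

**15 to 13.** The bond between the acyl carbon (later a5) and the diazo carbon (later a2) is cut, giving acid 13 and a one-carbon diazo nucleophile, joined through acid chloride 14. No strong base is involved, which matters because the benzylic lactone C–H of the phthalide is acidic.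

**13 to 12 to 7 and 11.** The ether bond O–a6 is cut on the vinyl carbon, giving phenol 7 and enol tosylate 11. Addition–elimination at an ester-activated alkene is far easier than arylation of a hindered phenol. An allyl ester is chosen in place of a methyl ester so that the acid can be freed under neutral palladium catalysis. Alkali would open the lactone and could expel the aryloxide by conjugate addition–elimination.

**11 to 10 to 8.** The a1–a6 bond is cut: a6 comes in as a formyl carbon by crossed Claisen condensation on the ester 8, and the enol is fixed as the E tosylate.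

**7 to 6 to 3 to 2 to 1.** The b6 carboxyl carbon is introduced by carboxylation of an aryllithium generated from bromide 3. Direct lithiation of 2 would go between the two methoxy groups, so the bromine is placed first by electrophilic substitution para to a methoxy group. The butyl chain comes from addition of a butyl nucleophile to aldehyde 1. In 6 the methoxy group next to the lactone carbonyl is the only one that can chelate a Lewis acid, which gives phenol 7 selectively.

**20 to 18 to 16 and 17.** The ynol ether is cut at the O–C(sp) bond. Alcohol 16 adds to the dichloroacetylene formed from 17, and double elimination/exchange on 18 gives the alkyne.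

## Alternatives that were turned down

**Alternative 1:** Ring B would be cut at b1–b2 and b5–b6. Forward, the aryloxy alkynoate A2 (made from the ring A phenol A4) adds to the silyloxy cyclohexadiene A3 in a Diels–Alder reaction. The bicyclo[2.2.2]octadiene then loses its saturated two-carbon bridge (Alder–Rickert) and leaves benzoate A1.
- For: the route is convergent and the polarities match (enol ether terminus of A3 onto the aryloxy-bearing alkyne carbon). The b5 carbon is already at the ketone oxidation level and the carboxyl is already an ester. On that point it is stronger than the chosen route, which must open a lactone and oxidise a carbinol late.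
- Against: the triple bond of A2 is a push–pull system whose acceptor strength is lowered by the aryloxy donor. The diene terminus that must bond to the ester-bearing alkyne carbon carries the fully substituted dithianyl carbon, so a very crowded bridgehead has to form. The extrusion needs high temperature. Afterwards the silyl ether must be exchanged for methyl, the dithiane removed by oxidative or thiophilic reagents next to an electron-rich ring A, and a doubly ortho-substituted benzoate hydrolysed.
- Comparison: A4 already contains the three ring A oxygens and would itself take several steps, including an extra oxidation of a pentylresorcinol. The chosen strategy builds that oxygen pattern and the ether in the same operation.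

**Alternative 2:** Ring B would be cut at b5–b6 and b3–b4. Forward, the aryloxyglutaconate A6 (again from A4) condenses under base with the ketal-protected methyl ketone A7: Knoevenagel condensation at the ketone, then attack of the methyl carbon on the far ester (Dieckmann type) and enolisation give the hydroxybenzoate A5.
- For: the glutaconate anion is symmetric, so there is no regiochemical question. The reagents are simple and no photochemistry or diazo compound is needed. The pentanoyl group is carried as a ketal and needs only mild acid at the end, again better than the late oxidation of the chosen route.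
- Against: the ketone of A7 is flanked by a quaternary ketal carbon, and Knoevenagel condensations of such hindered ketones are slow and reversible. The ring closure needs the right alkene geometry and a vinylogous deprotonation. The new b3 hydroxyl must still be methylated, and the hindered ester hydrolysed.
- Comparison: like Alternative 1, it moves the real problem into A4, whose hindered hydroxyl must also add to the glutaconate precursor. The chosen route starts ring A from an acyclic ester and needs no trioxygenated arene.

**Alternative 3:** Ring A would be cut at a6–a1 and a4–a5. Forward, the aryloxymalonate A9 (from phenol 7 by O-alkylation) adds in a Michael reaction to enone A10, and the methyl ketone carbon then attacks a malonate ester. The cyclohexanedione ester A8 would then need loss of its ester group and dehydrogenation to become the resorcinol.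
- For: this is the classical way to pentylresorcinols. The reagents are cheap, the sequence is shorter than the chosen one, and both ring A hydroxyls come out free, so no protecting group is needed on ring A. On step count and on precedent for the ring construction it is the stronger plan.
- Against: a6 stays an sp3 carbon bearing the aryloxy group through several steps. Once the ester is gone, the ring can aromatise simply by expelling the aryloxide, which competes directly with the wanted dehydrogenation. The usual aromatising agents are electrophilic halogens, which would also attack the activated ring B. The methoxide and hydrolysis steps open the lactone.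
- Comparison: in the chosen route a6 is sp2 from the vinyl ether to the arene, except in the dienone that aromatises by a proton shift. No oxidant is needed to reach the aromatic level.

Key step: step 12

Remark on the chemistry: the target is treated as the open keto acid as drawn (its hydroxy-lactone tautomer is the same compound in equilibrium), and all phthalide intermediates are racemic because their only stereocentre is removed in step 15.

## Route

Step 1
Reactants: 1 3,5-dimethoxybenzaldehyde
Product: 2 racemic 1-(3,5-dimethoxyphenyl)pentan-1-ol
Conditions: BuMgBr, THF, 0 °C to rt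
Reagents that add atoms: butylmagnesium bromide, CCCC[Mg]Br
Why: Grignard addition to an aryl aldehyde; the carbinol centre is formed racemic and is erased in step 15.

Step 2
Reactants: 2 racemic 1-(3,5-dimethoxyphenyl)pentan-1-ol
Product: 3 racemic 1-(2-bromo-3,5-dimethoxyphenyl)pentan-1-ol
Conditions: NBS, MeCN, 0 °C to rt
Reagents that add atoms: N-bromosuccinimide, O=C1CCC(=O)N1Br
Why: Electrophilic aromatic bromination; the carbon ortho to the carbinol is para to one methoxy group and ortho to the other and is less crowded than the carbon between the two methoxy groups, as is usual for 3,5-dimethoxybenzyl alcohols.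

Step 3
Reactants: 3 racemic 1-(2-bromo-3,5-dimethoxyphenyl)pentan-1-ol
Product: 6 racemic 3-butyl-5,7-dimethoxyisobenzofuran-1(3H)-one, via dilithio alkoxide 4 (not isolated), via hydroxy acid 5 (not isolated)
Conditions: BuLi (2.2 equiv), THF, −78 °C; CO2; aq. HCl, rt
Reagents that add atoms: carbon dioxide, O=C=O
Why: Deprotonation of the hydroxyl and bromine–lithium exchange give the aryllithium, which is carboxylated; on acidification the gamma-hydroxy acid closes to the five-membered lactone.

Step 4
Reactants: 6 racemic 3-butyl-5,7-dimethoxyisobenzofuran-1(3H)-one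
Product: 7 racemic 3-butyl-7-hydroxy-5-methoxyisobenzofuran-1(3H)-one
Conditions: BCl3 (1.1 equiv), CH2Cl2, −78 to 0 °C
Reagents that add atoms: none
Why: Lewis acid demethylation directed by chelation between the lactone carbonyl and the neighbouring methoxy oxygen; the 5-methoxy group cannot chelate and should stay.

Step 5
Reactants: 8 allyl heptanoate
Product: 10 racemic allyl 2-formylheptanoate, via lithium enolate 9 (not isolated)
Conditions: LiN(iPr)2, THF, −78 °C; HCO2Et (3 equiv), −78 to 0 °C; aq. HCl
Reagents that add atoms: ethyl formate, CCOC=O
Why: Crossed Claisen formylation of an ester enolate; the product is held as its stabilised enolate until the quench, which should prevent further condensation and ester exchange.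

Step 6
Reactants: 10 racemic allyl 2-formylheptanoate
Product: 11 allyl (2E)-2-{[(4-methylbenzenesulfonyl)oxy]methylidene}heptanoate
Conditions: TsCl, N-methylimidazole (cat.), Et3N, CH2Cl2, 0 °C
Reagents that add atoms: 4-methylbenzenesulfonyl chloride, Cc1ccc(cc1)S(Cl)(=O)=O
Why: O-sulfonylation of the enol of an alpha-formyl ester; with amine base the E enol tosylate (sulfonate trans to the ester) is the expected isomer.

Step 7
Reactants: 7 racemic 3-butyl-7-hydroxy-5-methoxyisobenzofuran-1(3H)-one; 11 allyl (2E)-2-{[(4-methylbenzenesulfonyl)oxy]methylidene}heptanoate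
Product: 12 racemic allyl (2E)-3-[(3-butyl-5-methoxy-1-oxo-1,3-dihydroisobenzofuran-7-yl)oxy]-2-pentylprop-2-enoate
Conditions: Cs2CO3, MeCN, rt to 40 °C
Reagents that add atoms: none
Why: Nucleophilic vinylic substitution by addition–elimination at a beta-sulfonyloxy acrylate; the ester-stabilised carbanion expels tosylate and should give the more stable E vinylogous carbonate with the aryloxy group trans to the ester.

Step 8
Reactants: 12 racemic allyl (2E)-3-[(3-butyl-5-methoxy-1-oxo-1,3-dihydroisobenzofuran-7-yl)oxy]-2-pentylprop-2-enoate
Product: 13 racemic (2E)-3-[(3-butyl-5-methoxy-1-oxo-1,3-dihydroisobenzofuran-7-yl)oxy]-2-pentylprop-2-enoic acid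
Conditions: Pd(PPh3)4 (3 mol %), HCO2H, Et3N, THF, rt
Reagents that add atoms: none
Why: Tsuji–Trost deallylation with formate as hydride donor to the allylpalladium intermediate; the neutral conditions should leave the lactone closed and the aryloxyacrylate untouched.

Step 9
Reactants: 13 racemic (2E)-3-[(3-butyl-5-methoxy-1-oxo-1,3-dihydroisobenzofuran-7-yl)oxy]-2-pentylprop-2-enoic acid
Product: 15 racemic (E)-3-{[(3-butyl-5-methoxy-1-oxo-1,3-dihydroisobenzofuran-7-yl)oxy]methylidene}-1-diazooctan-2-one, via acid chloride 14 (not isolated)
Conditions: (COCl)2, DMF (cat.), CH2Cl2, 0 °C; evaporate; CH2N2 (3 equiv), Et2O, 0 °C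
Reagents that add atoms: diazomethane, C=[N+]=[N-]
Why: Acylation of diazomethane as in the first stage of the Arndt–Eistert sequence, with the excess reagent taking up HCl. The alkene is trisubstituted and carries an oxygen donor, so it should be a poor dipolarophile and its geometry should be kept.

Step 10
Reactants: 16 benzyl alcohol; 17 trichloroethylene
Product: 18 benzyl (E)-1,2-dichloroethenyl ether
Conditions: KH, THF, 0 °C to rt
Reagents that add atoms: none
Why: Base-induced loss of HCl from 17 gives dichloroacetylene, to which the alkoxide adds in anti fashion to give the E dichlorovinyl ether, a standard entry to ynol ethers.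

Step 11
Reactants: 18 benzyl (E)-1,2-dichloroethenyl ether
Product: 20 benzyl ethynyl ether, via lithium alkynyl ether 19 (not isolated)
Conditions: BuLi (2.3 equiv), THF, −78 °C; aq. NH4Cl, −78 °C; kept cold and used at once
Reagents that add atoms: none
Why: Deprotonation with loss of LiCl and then chlorine–lithium exchange give the lithium alkynyl ether, which is protonated cold. The product is kept below room temperature because benzyl alkynyl ethers rearrange sigmatropically on warming.

Step 12
Reactants: 15 racemic (E)-3-{[(3-butyl-5-methoxy-1-oxo-1,3-dihydroisobenzofuran-7-yl)oxy]methylidene}-1-diazooctan-2-one; 20 benzyl ethynyl ether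
Product: 25 racemic 7-[4-(benzyloxy)-2-hydroxy-6-pentylphenoxy]-3-butyl-5-methoxyisobenzofuran-1(3H)-one, via vinylketene 21 (not isolated), via cyclobutenone 22 (not isolated), via dienylketene 23 (not isolated), via cyclohexadienone 24 (not isolated)
Conditions: hν (350–365 nm, Pyrex), 20 (3 equiv), ClCH2CH2Cl (0.05 M, degassed), 15–20 °C; remove excess 20 under high vacuum below 25 °C; ClCH2CH2Cl, 80 °C
Reagents that add atoms: none
Why: Light expels N2 from 15 and the alkenyl group shifts to the diazo carbon (Wolff rearrangement, a1–a2), giving vinylketene 21. The unsubstituted carbon of 20 attacks the ketene carbon and the four-membered ring of 22 closes by ketene–alkyne (2+2) cycloaddition (a4–a5 and a2–a3). Reversible four-electron electrocyclic opening of 22 gives dienylketene 23, whose six-electron electrocyclisation closes the six-membered ring (a5–a6) to dienone 24, and a proton shift gives phenol 25. The closest known reaction is the Danheiser benzannulation in its photochemical Wolff form, which is established for alpha-diazo enones with alkoxy- and silyloxyalkynes; only the aryloxy group on the alkene terminus is new to the substrate. No stereocentre is created that persists: those of 22 and 24 vanish on aromatisation and the phthalide centre is untouched. The step needs regioselective union of ketene and alkyne, and the oxygen donor of 20 polarises the triple bond so that its CH carbon goes to the ketene carbon. This puts the benzyloxy carbon a3 meta to the free hydroxyl carbon a5 and leaves a6 next to a5. The E geometry of 15 holds the aryloxy group away from the carbene and turns it outward in the electrocyclisation, the lactone keeps an aryl ketone chromophore out of the photolysis, and the excess of 20 is removed before warming so that it cannot rearrange.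

Step 13
Reactants: 25 racemic 7-[4-(benzyloxy)-2-hydroxy-6-pentylphenoxy]-3-butyl-5-methoxyisobenzofuran-1(3H)-one
Product: 26 racemic 7-[2,4-bis(benzyloxy)-6-pentylphenoxy]-3-butyl-5-methoxyisobenzofuran-1(3H)-one
Conditions: BnBr, K2CO3, DMF, rt
Reagents that add atoms: benzyl bromide, BrCc1ccccc1
Why: Williamson etherification of the phenol; carbonate in DMF should not open the lactone.

Step 14
Reactants: 26 racemic 7-[2,4-bis(benzyloxy)-6-pentylphenoxy]-3-butyl-5-methoxyisobenzofuran-1(3H)-one
Product: 28 racemic benzyl 2-[2,4-bis(benzyloxy)-6-pentylphenoxy]-6-(1-hydroxypentyl)-4-methoxybenzoate, via potassium carboxylate 27 (not isolated)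
Conditions: KOH (1.1 equiv), THF–H2O, 50 °C; evaporate; BnBr, DMF, rt; used directly in step 15
Reagents that add atoms: potassium hydroxide, [K+].[OH-]; benzyl bromide, BrCc1ccccc1
Why: Saponification of the lactone gives the hydroxy carboxylate, and SN2 alkylation of the carboxylate gives the benzyl ester. The secondary alcohol is not alkylated without a strong base, and the ester is taken on at once so that it cannot close back to the lactone.

Step 15
Reactants: 28 racemic benzyl 2-[2,4-bis(benzyloxy)-6-pentylphenoxy]-6-(1-hydroxypentyl)-4-methoxybenzoate
Product: 29 benzyl 2-[2,4-bis(benzyloxy)-6-pentylphenoxy]-4-methoxy-6-pentanoylbenzoate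
Conditions: Dess–Martin periodinane, pyridine, CH2Cl2, 0 °C to rt
Reagents that add atoms: none
Why: Dess–Martin oxidation of a secondary benzylic alcohol under buffered, non-aqueous conditions; the ether-protected ring A should be inert and the ketone ends the risk of relactonisation.

Step 16
Reactants: 29 benzyl 2-[2,4-bis(benzyloxy)-6-pentylphenoxy]-4-methoxy-6-pentanoylbenzoate
Product: 30 2-(2,4-dihydroxy-6-pentylphenoxy)-4-methoxy-6-pentanoylbenzoic acid
Conditions: H2 (1 atm), Pd/C, EtOAc, rt, stopped at full debenzylation
Reagents that add atoms: none
Why: Catalytic hydrogenolysis of two aryl benzyl ethers and one benzyl ester; at low pressure in a neutral solvent these should cleave faster than the aryl ketone is reduced, and the methyl ether is inert.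

## Compound list

1 | 3,5-dimethoxybenzaldehyde | COc1cc(C=O)cc(OC)c1 | starting material
2 | racemic 1-(3,5-dimethoxyphenyl)pentan-1-ol | CCCCC(O)c1cc(OC)cc(OC)c1 | intermediate
3 | racemic 1-(2-bromo-3,5-dimethoxyphenyl)pentan-1-ol | CCCCC(O)c1cc(OC)cc(OC)c1Br | intermediate
4 | lithium 1-(2-lithio-3,5-dimethoxyphenyl)pentan-1-olate (racemic) | [Li]OC(CCCC)c1cc(OC)cc(OC)c1[Li] | intermediate
5 | racemic 2-(1-hydroxypentyl)-4,6-dimethoxybenzoic acid | CCCCC(O)c1cc(OC)cc(OC)c1C(=O)O | intermediate
6 | racemic 3-butyl-5,7-dimethoxyisobenzofuran-1(3H)-one | CCCCC1OC(=O)c2c(OC)cc(OC)cc21 | intermediate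
7 | racemic 3-butyl-7-hydroxy-5-methoxyisobenzofuran-1(3H)-one | CCCCC1OC(=O)c2c(O)cc(OC)cc21 | intermediate
8 | allyl heptanoate (prop-2-en-1-yl heptanoate) | CCCCCCC(=O)OCC=C | starting material
9 | lithium enolate of allyl heptanoate | CCCCCC=C(O[Li])OCC=C | intermediate
10 | racemic allyl 2-formylheptanoate (in equilibrium with its enol) | CCCCCC(C=O)C(=O)OCC=C | intermediate
11 | allyl (2E)-2-{[(4-methylbenzenesulfonyl)oxy]methylidene}heptanoate | CCCCC/C(=C\OS(=O)(=O)c1ccc(C)cc1)C(=O)OCC=C | intermediate
12 | racemic allyl (2E)-3-[(3-butyl-5-methoxy-1-oxo-1,3-dihydroisobenzofuran-7-yl)oxy]-2-pentylprop-2-enoate | CCCCC/C(=C\Oc1cc(OC)cc2c1C(=O)OC2CCCC)C(=O)OCC=C | intermediate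
13 | racemic (2E)-3-[(3-butyl-5-methoxy-1-oxo-1,3-dihydroisobenzofuran-7-yl)oxy]-2-pentylprop-2-enoic acid | CCCCC/C(=C\Oc1cc(OC)cc2c1C(=O)OC2CCCC)C(=O)O | intermediate
14 | racemic (2E)-3-[(3-butyl-5-methoxy-1-oxo-1,3-dihydroisobenzofuran-7-yl)oxy]-2-pentylprop-2-enoyl chloride | CCCCC/C(=C\Oc1cc(OC)cc2c1C(=O)OC2CCCC)C(=O)Cl | intermediate
15 | racemic (E)-3-{[(3-butyl-5-methoxy-1-oxo-1,3-dihydroisobenzofuran-7-yl)oxy]methylidene}-1-diazooctan-2-one | CCCCC/C(=C\Oc1cc(OC)cc2c1C(=O)OC2CCCC)C(=O)C=[N+]=[N-] | intermediate
16 | benzyl alcohol | OCc1ccccc1 | starting material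
17 | trichloroethylene | ClC=C(Cl)Cl | starting material
18 | benzyl (E)-1,2-dichloroethenyl ether | Cl/C=C(/Cl)OCc1ccccc1 | intermediate
19 | lithium (benzyloxy)ethynide | [Li]C#COCc1ccccc1 | intermediate
20 | benzyl ethynyl ether | C#COCc1ccccc1 | intermediate
21 | racemic 3-butyl-5-methoxy-7-{[(1E)-4-oxo-2-pentylbuta-1,3-dien-1-yl]oxy}isobenzofuran-1(3H)-one | CCCCC/C(=C\Oc1cc(OC)cc2c1C(=O)OC2CCCC)C=C=O | intermediate
22 | 3-(benzyloxy)-4-{(1E)-1-[(3-butyl-5-methoxy-1-oxo-1,3-dihydroisobenzofuran-7-yl)oxy]hept-1-en-2-yl}cyclobut-2-en-1-one, mixture of diastereomers | CCCCC/C(=C\Oc1cc(OC)cc2c1C(=O)OC2CCCC)C1C(=O)C=C1OCc1ccccc1 | intermediate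
23 | racemic 7-{[(1E,3E)-4-(benzyloxy)-6-oxo-2-pentylhexa-1,3,5-trien-1-yl]oxy}-3-butyl-5-methoxyisobenzofuran-1(3H)-one | O=C=C/C(OCc1ccccc1)=C\C(CCCCC)=C\Oc1cc(OC)cc2c1C(=O)OC2CCCC | intermediate
24 | 3-(benzyloxy)-6-[(3-butyl-5-methoxy-1-oxo-1,3-dihydroisobenzofuran-7-yl)oxy]-5-pentylcyclohexa-2,4-dien-1-one, mixture of diastereomers | O=C1C=C(OCc2ccccc2)C=C(CCCCC)C1Oc1cc(OC)cc2c1C(=O)OC2CCCC | intermediate
25 | racemic 7-[4-(benzyloxy)-2-hydroxy-6-pentylphenoxy]-3-butyl-5-methoxyisobenzofuran-1(3H)-one | CCCCCc1cc(OCc2ccccc2)cc(O)c1Oc1cc(OC)cc2c1C(=O)OC2CCCC | intermediate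
26 | racemic 7-[2,4-bis(benzyloxy)-6-pentylphenoxy]-3-butyl-5-methoxyisobenzofuran-1(3H)-one | CCCCCc1cc(OCc2ccccc2)cc(OCc2ccccc2)c1Oc1cc(OC)cc2c1C(=O)OC2CCCC | intermediate
27 | racemic potassium 2-[2,4-bis(benzyloxy)-6-pentylphenoxy]-6-(1-hydroxypentyl)-4-methoxybenzoate | CCCCCc1cc(OCc2ccccc2)cc(OCc2ccccc2)c1Oc1cc(OC)cc(C(O)CCCC)c1C(=O)[O-].[K+] | intermediate
28 | racemic benzyl 2-[2,4-bis(benzyloxy)-6-pentylphenoxy]-6-(1-hydroxypentyl)-4-methoxybenzoate | CCCCCc1cc(OCc2ccccc2)cc(OCc2ccccc2)c1Oc1cc(OC)cc(C(O)CCCC)c1C(=O)OCc1ccccc1 | intermediate
29 | benzyl 2-[2,4-bis(benzyloxy)-6-pentylphenoxy]-4-methoxy-6-pentanoylbenzoate | CCCCCc1cc(OCc2ccccc2)cc(OCc2ccccc2)c1Oc1cc(OC)cc(C(=O)CCCC)c1C(=O)OCc1ccccc1 | intermediate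
30 | 2-(2,4-dihydroxy-6-pentylphenoxy)-4-methoxy-6-pentanoylbenzoic acid | CCCCCc1cc(O)cc(O)c1Oc1cc(OC)cc(C(=O)CCCC)c1C(=O)O | target

## Step count and uncertain steps

Total step count: 16. Longest linear sequence: 12 steps (steps 1–4, 7–9 and 12–16, from 1).

**Step 12 (key step).** The ketene intermediates may be intercepted by the phenol already formed or by traces of moisture before the cycloaddition. Light-induced E/Z isomerisation of 15 would bring the ether oxygen within reach of the carbene and slow the final electrocyclisation. Sigmatropic rearrangement of 20 would remove the alkyne partner if the mixture warms too early. Fallback, setting out from 7 and returning at 26: commercial 5-pentylbenzene-1,3-diol is dibenzylated to 1,3-bis(benzyloxy)-5-pentylbenzene F1 and iodinated with N-iodosuccinimide para to one benzyloxy group to give 1,5-bis(benzyloxy)-2-iodo-3-pentylbenzene F2. F2 is coupled with phenol 7 in an Ullmann diaryl ether synthesis (CuI, picolinic acid, K3PO4, DMSO, 90 °C) to give 26, which enters step 14.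

**Step 9.** Dipolar cycloaddition of diazomethane to the acrylate double bond, or capture of HCl by the diazoketone, would consume material. Fallback, setting out from 13 through 14 and returning at 15: Negishi acylation of 14 with MeZnCl and Pd(PPh3)4 gives the methyl ketone (E)-3-{[(3-butyl-5-methoxy-1-oxo-1,3-dihydroisobenzofuran-7-yl)oxy]methylidene}octan-2-one F3. Its kinetic enolate (LiN(SiMe3)2, −78 °C) is acylated with 2,2,2-trifluoroethyl trifluoroacetate to the diketone (E)-5-{[(3-butyl-5-methoxy-1-oxo-1,3-dihydroisobenzofuran-7-yl)oxy]methylidene}-1,1,1-trifluorodecane-2,4-dione F4. Detrifluoroacetylative diazo transfer (methanesulfonyl azide, Et3N, H2O, MeCN) then gives 15.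

**Step 7.** The phenoxide may attack the sulfonyl sulfur instead of the vinyl carbon, and addition at the trisubstituted beta carbon by a hydrogen-bonded, hindered phenol may be slow. Fallback, setting out from 10 and returning at 12: this replaces the sulfonate by a vinyl halide and direct displacement by amine catalysis. Vilsmeier chlorination of 10 ((COCl)2, DMF, CH2Cl2) gives allyl 3-chloro-2-pentylprop-2-enoate F5 as an E/Z mixture, which has no sulfonyl centre. F5 reacts with 7 under DABCO catalysis (K2CO3, MeCN) through the vinylammonium salt and should converge on the E isomer 12.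

**Step 14.** The hydroxy ester may close back to the lactone with loss of benzyl alcohol before it is oxidised. Fallback, setting out from 27 and returning at 30: the carboxylate 27 is oxidised in its cold alkaline solution with KMnO4, the classical conversion of opened phthalides into 2-acylbenzoic acids, to give 2-[2,4-bis(benzyloxy)-6-pentylphenoxy]-4-methoxy-6-pentanoylbenzoic acid F6. Hydrogenolysis of F6 over Pd/C gives 30.

**Step 16.** Over-reduction of the aryl ketone, followed by closure to the lactone, or hydrogenolysis at the benzylic carbon of the hydroxy-lactone tautomer may compete with debenzylation. Fallback, setting out from 29 and returning at 30: all three benzyl groups are removed without a reductant by BCl3 with pentamethylbenzene as cation scavenger in CH2Cl2 at −78 °C. The unchelated b3 methyl ether should survive, and no new compound is made.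

## Further compounds

F1 | step 12 | 1,3-bis(benzyloxy)-5-pentylbenzene | CCCCCc1cc(OCc2ccccc2)cc(OCc2ccccc2)c1
F2 | step 12 | 1,5-bis(benzyloxy)-2-iodo-3-pentylbenzene | CCCCCc1cc(OCc2ccccc2)cc(OCc2ccccc2)c1I
F3 | step 9 | racemic (E)-3-{[(3-butyl-5-methoxy-1-oxo-1,3-dihydroisobenzofuran-7-yl)oxy]methylidene}octan-2-one | CCCCC/C(=C\Oc1cc(OC)cc2c1C(=O)OC2CCCC)C(C)=O
F4 | step 9 | racemic (E)-5-{[(3-butyl-5-methoxy-1-oxo-1,3-dihydroisobenzofuran-7-yl)oxy]methylidene}-1,1,1-trifluorodecane-2,4-dione | CCCCC/C(=C\Oc1cc(OC)cc2c1C(=O)OC2CCCC)C(=O)CC(=O)C(F)(F)F
F5 | step 7 | allyl 3-chloro-2-pentylprop-2-enoate, E/Z mixture | CCCCCC(=CCl)C(=O)OCC=C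
F6 | step 14 | 2-[2,4-bis(benzyloxy)-6-pentylphenoxy]-4-methoxy-6-pentanoylbenzoic acid | CCCCCc1cc(OCc2ccccc2)cc(OCc2ccccc2)c1Oc1cc(OC)cc(C(=O)CCCC)c1C(=O)O
F0 | step 16 | none | none
A1 | alternative 1 | methyl 2-[2,4-bis(benzyloxy)-6-pentylphenoxy]-6-(2-butyl-1,3-dithian-2-yl)-4-(trimethylsilyloxy)benzoate | CCCCCc1cc(OCc2ccccc2)cc(OCc2ccccc2)c1Oc1cc(O[Si](C)(C)C)cc(C2(CCCC)SCCCS2)c1C(=O)OC
A2 | alternative 1 | methyl 3-[2,4-bis(benzyloxy)-6-pentylphenoxy]prop-2-ynoate | CCCCCc1cc(OCc2ccccc2)cc(OCc2ccccc2)c1OC#CC(=O)OC
A3 | alternative 1 | 2-butyl-2-[3-(trimethylsilyloxy)cyclohexa-1,3-dien-1-yl]-1,3-dithiane | CCCCC1(SCCCS1)C1=CC(O[Si](C)(C)C)=CCC1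
A4 | alternative 1 | 2,4-bis(benzyloxy)-6-pentylphenol | CCCCCc1cc(OCc2ccccc2)cc(OCc2ccccc2)c1O
A5 | alternative 2 | methyl 2-[2,4-bis(benzyloxy)-6-pentylphenoxy]-6-(2-butyl-1,3-dioxolan-2-yl)-4-hydroxybenzoate | CCCCCc1cc(OCc2ccccc2)cc(OCc2ccccc2)c1Oc1cc(O)cc(C2(CCCC)OCCO2)c1C(=O)OC
A6 | alternative 2 | dimethyl 3-[2,4-bis(benzyloxy)-6-pentylphenoxy]pent-2-enedioate | CCCCCc1cc(OCc2ccccc2)cc(OCc2ccccc2)c1OC(CC(=O)OC)=CC(=O)OC
A7 | alternative 2 | 1-(2-butyl-1,3-dioxolan-2-yl)ethan-1-one | CC(=O)C1(CCCC)OCCO1
A8 | alternative 3 | methyl 1-[(3-butyl-5-methoxy-1-oxo-1,3-dihydroisobenzofuran-7-yl)oxy]-2,4-dioxo-6-pentylcyclohexane-1-carboxylate, mixture of diastereomers | CCCCCC1CC(=O)CC(=O)C1(Oc1cc(OC)cc2c1C(=O)OC2CCCC)C(=O)OC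
A9 | alternative 3 | racemic dimethyl 2-[(3-butyl-5-methoxy-1-oxo-1,3-dihydroisobenzofuran-7-yl)oxy]propanedioate | COC(=O)C(Oc1cc(OC)cc2c1C(=O)OC2CCCC)C(=O)OC
A10 | alternative 3 | (E)-non-3-en-2-one | CCCCC/C=C/C(C)=O
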